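The pyrrole (ring A) is disconnected at N1–C5 and C2–C3. The key step exploits that the formyl carbon, C2, C3, C4, C5 and the nonadecyl chain form one unbranched C24 line bridged only by N1, with C3 and C4 unsubstituted: methyl N-tosylglycinate supplies N1, C2 and the future formyl carbon, docos-2-ynal supplies C3–C5 and the chain. One base-mediated aza-Michael/aldol/dehydration cascade joins them, closing ring A at the pyrrole oxidation level with the chain fixed at C5. The precursor pair is thus a linear 2-alkynal and an N-sulfonylglycine ester; the ester is reduced to the aldehyde level afterwards while the sulfonyl group still protects the ring.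

Key step: step 4

Remark on the chemistry: compounds 5, 11 and F1 contain stereocentres that form without control (racemic; 11 and F1 as diastereomer mixtures) and are erased before the next isolated compound, so their SMILES carry no configuration. The target has no stereocentre.

Step 1
Reactants: 1 1-bromononadecane; 2 lithium acetylide–ethylenediamine complex
Product: 3 henicos-1-yne
Conditions: DMSO/THF, 10 °C to rt
Reagents that add atoms: none
Why: SN2 alkylation of an acetylide anion by an unhindered primary bromide in a dipolar aprotic medium, with THF keeping the waxy bromide in solution.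

Step 2
Reactants: 3 henicos-1-yne
Product: 6 docos-2-ynal, via lithium henicos-1-yn-1-ide 4 (not isolated), via lithium hemiaminal alkoxide 5 (not isolated)
Conditions: n-BuLi, THF, −78 °C; DMF, −78 °C to rt; inverse quench into aq. KH2PO4/MTBE, 0 °C
Reagents that add atoms: N,N-dimethylformamide, CN(C)C=O
Why: Formylation of a lithium alkynide with a formamide (Bouveault-type aldehyde synthesis), in which adduct 5 should hold until the inverse quench into acidic phosphate buffer releases the ynal and protonates dimethylamine so that it cannot add to the triple bond.

Step 3
Reactants: 7 glycine methyl ester hydrochloride; 8 4-toluenesulfonyl chloride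
Product: 9 methyl N-tosylglycinate
Conditions: Et3N, CH2Cl2, 0 °C to rt
Reagents that add atoms: none
Why: N-sulfonylation of a primary amine by a sulfonyl chloride, with Et3N freeing the amine from its salt and taking up HCl, and the acidic monosulfonamide should not react a second time.

Step 4
Reactants: 6 docos-2-ynal; 9 methyl N-tosylglycinate
Product: 12 methyl 5-nonadecyl-1-tosyl-1H-pyrrole-2-carboxylate, via Z-enaminal 10 (not isolated), via hydroxydihydropyrrole aldol adduct 11 (not isolated)
Conditions: Cs2CO3, MeCN/THF, 0 °C to rt, slow addition of 6
Reagents that add atoms: none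
Why: Cs2CO3 should deprotonate only the sulfonamide N–H of 9, and this soft nitrogen anion adds 1,4 to C3 of ynal 6 (the N1–C5 bond), the anti addition placing nitrogen and formyl group cis in the push-pull enaminal 10, whose double bond can equilibrate in any case. The methylene of 10, acidified by the ester and the N-sulfonyl group, then closes ring A by a 5-exo-trig (enolexo) intramolecular aldol addition onto the formyl carbon (the C2–C3 bond) to give 11. E1cB loss of water across C2–C3 is driven by aromatisation and erases both transient stereocentres of 11, so no stereocontrol is required. The closest known reaction type is the Kenner-type pyrrole synthesis, the aza-Michael/aldol condensation of N-sulfonylglycine esters with enones, enals and ynones; because the ynal already holds the pyrrole oxidation level, the sulfonyl group stays on nitrogen and C3 and C4 remain unsubstituted. The selectivity needed is regiochemical, nitrogen to the chain-bearing alkyne carbon and the glycine carbon to the formyl carbon: it is secured by the much greater acidity of N–H over C–H, which makes nitrogen the only nucleophile at the outset, and an initial carbon aldol followed by 5-endo-dig attack of nitrogen would converge on the same pyrrole.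

Step 5
Reactants: 12 methyl 5-nonadecyl-1-tosyl-1H-pyrrole-2-carboxylate
Product: 13 (5-nonadecyl-1-tosyl-1H-pyrrol-2-yl)methanol
Conditions: iBu2AlH (DIBAL-H), CH2Cl2, −78 to 0 °C; aq. KNaC4H4O6 (potassium sodium tartrate)
Reagents that add atoms: none
Why: Hydride reduction of an ester to the primary alcohol at low temperature, where the N-sulfonyl group should be retained and keeps the ring electron-poor, so the hydroxymethyl product cannot ionise to an azafulvene and be over-reduced.

Step 6
Reactants: 13 (5-nonadecyl-1-tosyl-1H-pyrrol-2-yl)methanol
Product: 14 5-nonadecyl-1-tosyl-1H-pyrrole-2-carbaldehyde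
Conditions: activated MnO2, CH2Cl2, rt
Reagents that add atoms: none
Why: MnO2 oxidation of a heteroaryl (benzylic-type) carbinol, which should stop at the aldehyde and leave the alkyl chain and the sulfonamide untouched.

Step 7
Reactants: 14 5-nonadecyl-1-tosyl-1H-pyrrole-2-carbaldehyde
Product: 15 5-nonadecyl-1H-pyrrole-2-carbaldehyde
Conditions: 5 M aq. NaOH, 1,4-dioxane/THF, rt; aq. NH4Cl
Reagents that add atoms: none
Why: Hydrolytic cleavage of the N-sulfonyl group by hydroxide attack at sulfur, easy because the 2-formylpyrrolide is a good leaving group; the aldehyde has no α-hydrogen, and the alcohol-free medium avoids an alkylating sulfonate ester.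

Compound list
1 | 1-bromononadecane | CCCCCCCCCCCCCCCCCCCBr | starting material
2 | lithium acetylide–ethylenediamine complex | [Li+].[C-]#C.NCCN | starting material
3 | henicos-1-yne | CCCCCCCCCCCCCCCCCCCC#C | intermediate
4 | lithium henicos-1-yn-1-ide (formed in the flask, not isolated) | CCCCCCCCCCCCCCCCCCCC#[C-].[Li+] | intermediate
5 | lithium 1-(dimethylamino)docos-2-yn-1-olate (racemic, formed in the flask, not isolated) | CCCCCCCCCCCCCCCCCCCC#CC([O-])N(C)C.[Li+] | intermediate
6 | docos-2-ynal | CCCCCCCCCCCCCCCCCCCC#CC=O | intermediate
7 | glycine methyl ester hydrochloride | COC(=O)CN.Cl | starting material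
8 | 4-toluenesulfonyl chloride | Cc1ccc(S(=O)(=O)Cl)cc1 | starting material
9 | methyl N-tosylglycinate (methyl 2-[(4-methylphenyl)sulfonylamino]acetate) | COC(=O)CNS(=O)(=O)c1ccc(C)cc1 | intermediate
10 | methyl N-[(2Z)-1-oxodocos-2-en-3-yl]-N-tosylglycinate, nitrogen and formyl group cis (formed in the flask, not isolated) | CCCCCCCCCCCCCCCCCCC/C(=C/C=O)N(CC(=O)OC)S(=O)(=O)c1ccc(C)cc1 | intermediate
11 | methyl 3-hydroxy-5-nonadecyl-1-tosyl-2,3-dihydro-1H-pyrrole-2-carboxylate (racemic diastereomer mixture, formed in the flask, not isolated) | CCCCCCCCCCCCCCCCCCCC1=CC(O)C(C(=O)OC)N1S(=O)(=O)c2ccc(C)cc2 | intermediate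
12 | methyl 5-nonadecyl-1-tosyl-1H-pyrrole-2-carboxylate | CCCCCCCCCCCCCCCCCCCc1ccc(C(=O)OC)n1S(=O)(=O)c2ccc(C)cc2 | intermediate
13 | (5-nonadecyl-1-tosyl-1H-pyrrol-2-yl)methanol | CCCCCCCCCCCCCCCCCCCc1ccc(CO)n1S(=O)(=O)c2ccc(C)cc2 | intermediate
14 | 5-nonadecyl-1-tosyl-1H-pyrrole-2-carbaldehyde | CCCCCCCCCCCCCCCCCCCc1ccc(C=O)n1S(=O)(=O)c2ccc(C)cc2 | intermediate
15 | 5-nonadecyl-1H-pyrrole-2-carbaldehyde | CCCCCCCCCCCCCCCCCCCc1ccc(C=O)[nH]1 | target

Total step count: 7. Longest linear sequence: 6 steps (steps 1, 2, 4, 5, 6 and 7 from 1-bromononadecane); step 3 is a one-step side branch.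

Steps most likely to fail

1. Step 4. What may go wrong: base-induced loss of the ynal (cleavage of the formyl group, propargyl-to-allenyl isomerisation, oligomerisation) outpacing the conjugate addition, or the cascade stalling before dehydration. Fallback: the order of bond formation is reversed with known chemistry, setting out from 6 and 9. The divalent tin enolate of 9 (LiN(iPr)2, then SnCl2, THF, −78 °C) should add to the formyl group of 6 in an intermolecular aldol addition at low temperature, where the ynal never meets free base. This forms the C2–C3 bond first and gives methyl 3-hydroxy-2-(tosylamino)tetracos-4-ynoate F1. AgNO3 on silica gel (CH2Cl2, rt) should then promote 5-endo-dig hydroamination of the alkyne by the sulfonamide nitrogen (the N1–C5 bond), which gives 11. Loss of water, on the support or with a trace of acid, returns the material to the route at 12.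

2. Step 5. What may go wrong: hydride attack at sulfur with loss of the sulfonyl group, after which the unprotected hydroxymethylpyrrole ionises to an azafulvene and is over-reduced or polymerises. Fallback: from 12 the ester carbon is given up instead of reduced. KOH in ethylene glycol at about 180 °C should cleave the sulfonamide and saponify the ester to 5-nonadecyl-1H-pyrrole-2-carboxylic acid F2 (as its potassium salt, not isolated), then decarboxylate it to 2-nonadecyl-1H-pyrrole F3. Vilsmeier–Haack formylation (POCl3, DMF, 0 °C to rt, then aq. NaOAc) at the only free α-position should then give the target, so the fallback returns at 15 and bypasses 13 and 14.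

3. Step 2. What may go wrong: conjugate addition of liberated dimethylamine to the ynal during the quench, or early collapse of the tetrahedral adduct followed by a second alkynide addition. Fallback: from 3 the aldehyde is reached through the alcohol oxidation level. Lithiation (n-BuLi, THF) and trapping with paraformaldehyde should give docos-2-yn-1-ol F4. Oxidation of this propargylic alcohol with activated MnO2 (CH2Cl2, rt) should then give the ynal with no amine present, and the fallback returns at 6.

Further compounds
F1 | step 4 | methyl 3-hydroxy-2-[(4-methylphenyl)sulfonylamino]tetracos-4-ynoate (racemic diastereomer mixture) | CCCCCCCCCCCCCCCCCCCC#CC(O)C(NS(=O)(=O)c1ccc(C)cc1)C(=O)OC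
F2 | step 5 | 5-nonadecyl-1H-pyrrole-2-carboxylic acid | CCCCCCCCCCCCCCCCCCCc1ccc(C(=O)O)[nH]1
F3 | step 5 | 2-nonadecyl-1H-pyrrole | CCCCCCCCCCCCCCCCCCCc1ccc[nH]1
F4 | step 2 | docos-2-yn-1-ol | CCCCCCCCCCCCCCCCCCCC#CCO
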